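The route rests on the bond between the ketone carbon (C3) of the 3(2H)-furanone ring and the adjacent quaternary carbon (C4), which carries the ring oxygen, a methyl group and the alkylidene carbon C5. With an acyl group placed on C5, C4 becomes the β-carbon of a Michael acceptor and C3 an acyl-anion carbon. The bond is therefore made by an enantioselective intramolecular Stetter reaction: an aldehyde, tethered through the future ring oxygen to an (E)-β-alkoxy enone, closes the five-membered ring and sets the quaternary stereocentre in one operation. The acetyl handle is then excised to a C5 aldehyde, which closes the ten-membered ring onto the butenolide γ-carbon by vinylogous aldol–elimination.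

Key step: step 13

Remark: atoms are numbered C1 (furanone carbon bearing the ring oxygen and the side chain), C2 (furanone CH), C3 (ketone), C4 (quaternary), C5 (alkylidene CH), C6 (enol-lactone carbon), C7 (butenolide β-carbon), C8 (ester-bearing carbinol), C9 (CH2), C10 (methyl-bearing CH), C11 (butenolide α-carbon), C12 (lactone carbonyl), C13 (acetoxymethyl carbon). The facial preference of the two chiral organocatalysts (steps 10 and 13) is assumed by analogy with simpler substrates; the antipodal catalyst would be used if the opposite face were delivered.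

Step 1
Reactants: 1 (R)-4-benzyl-3-propanoyl-1,3-oxazolidin-2-one; 2 2,3-dibromoprop-1-ene
Product: 4 (R)-4-benzyl-3-[(2S)-4-bromo-2-methylpent-4-enoyl]-1,3-oxazolidin-2-one, via sodium (Z)-enolate 3 (not isolated)
Conditions: NaN(SiMe3)2, THF, −78 °C; then 2, −78 to −40 °C
Reagents that add atoms: none
Why: The chelated sodium (Z)-enolate should be alkylated by the allylic bromide on the face opposite the benzyl group (oxazolidinone-auxiliary Evans alkylation), which sets C10 as (S) and leaves the vinylic bromide untouched.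

Step 2
Reactants: 4 (R)-4-benzyl-3-[(2S)-4-bromo-2-methylpent-4-enoyl]-1,3-oxazolidin-2-one
Product: 5 (2S)-4-bromo-2-methylpent-4-en-1-ol
Conditions: LiBH4, MeOH (1 equiv), Et2O, 0 °C
Reagents that add atoms: none
Why: Reductive cleavage of the imide by borohydride should give the primary alcohol and the recoverable auxiliary without touching the stereocentre or the vinyl bromide.

Step 3
Reactants: 5 (2S)-4-bromo-2-methylpent-4-en-1-ol
Product: 6 {[(2S)-4-bromo-2-methylpent-4-en-1-yl]oxy}triethylsilane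
Conditions: Et3SiCl, imidazole, CH2Cl2, 0 °C
Reagents that add atoms: chlorotriethylsilane CC[Si](Cl)(CC)CC
Why: Standard silylation of a primary alcohol; the triethylsilyl ether tolerates Grignard formation and can later be oxidised directly.

Step 4
Reactants: 6 {[(2S)-4-bromo-2-methylpent-4-en-1-yl]oxy}triethylsilane; 7 but-2-yne-1,4-diol
Product: 11 3-(hydroxymethyl)-4-[(4S)-4-methyl-5-(triethylsilyloxy)pent-1-en-2-yl]furan-2(5H)-one, via bis(chloromagnesium) butynediolate 8 (not isolated), via alkenyl Grignard reagent 9 (not isolated), via cyclic alkenylmagnesium chelate 10 (not isolated)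
Conditions: 7, i-PrMgCl (2 equiv), THF, 0 °C; 6, Mg, THF, 45 °C; combine, THF/toluene, 80 °C; CO2, 0 °C; aqueous citric acid
Reagents that add atoms: carbon dioxide O=C=O
Why: Hydroxyl-directed anti-carbomagnesiation of the propargylic alkoxide should give a five-membered alkenylmagnesium chelate that is carboxylated with retention; the resulting (Z)-γ-hydroxy acid lactonises on acidification to the 3,4-disubstituted butenolide, and the symmetry of the diol removes any regiochemical question.

Step 5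
Reactants: 11 3-(hydroxymethyl)-4-[(4S)-4-methyl-5-(triethylsilyloxy)pent-1-en-2-yl]furan-2(5H)-one
Product: 12 3-{[(tert-butyldimethylsilyl)oxy]methyl}-4-[(4S)-4-methyl-5-(triethylsilyloxy)pent-1-en-2-yl]furan-2(5H)-one
Conditions: t-BuMe2SiCl, imidazole, DMF, 23 °C
Reagents that add atoms: tert-butylchlorodimethylsilane CC(C)(C)[Si](C)(C)Cl
Why: Silylation masks the C13 hydroxyl, so that no hemiketal forms with the ketone made next and the group is not ionised under later Lewis-acidic conditions.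

Step 6
Reactants: 12 3-{[(tert-butyldimethylsilyl)oxy]methyl}-4-[(4S)-4-methyl-5-(triethylsilyloxy)pent-1-en-2-yl]furan-2(5H)-one
Product: 14 3-{[(tert-butyldimethylsilyl)oxy]methyl}-4-[(3S)-3-methyl-4-(triethylsilyloxy)butanoyl]furan-2(5H)-one, via secondary ozonide 13 (not isolated)
Conditions: O3, CH2Cl2, −78 °C; then Me2S, −78 to 23 °C
Reagents that add atoms: ozone [O-][O+]=O
Why: In this ozonolysis the 1,1-disubstituted alkene should react in preference to the tetrasubstituted, ester-conjugated butenolide alkene, and reductive work-up gives the C8 ketone.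

Step 7
Reactants: 14 3-{[(tert-butyldimethylsilyl)oxy]methyl}-4-[(3S)-3-methyl-4-(triethylsilyloxy)butanoyl]furan-2(5H)-one
Product: 15 3-{[(tert-butyldimethylsilyl)oxy]methyl}-4-[(1S,3S)-1-hydroxy-3-methyl-4-(triethylsilyloxy)butyl]furan-2(5H)-one
Conditions: (R)-2-methyl-CBS-oxazaborolidine (20 mol%), BH3·SMe2, THF, −30 °C
Reagents that add atoms: none
Why: In the Corey–Bakshi–Shibata reduction the oxazaborolidine distinguishes the sp2 butenolide carbon (large) from the methylene arm (small), so the (R)-catalyst should give the (S)-carbinol at C8.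

Step 8
Reactants: 15 3-{[(tert-butyldimethylsilyl)oxy]methyl}-4-[(1S,3S)-1-hydroxy-3-methyl-4-(triethylsilyloxy)butyl]furan-2(5H)-one
Product: 16 (1S,3S)-1-(4-{[(tert-butyldimethylsilyl)oxy]methyl}-5-oxo-2,5-dihydrofuran-3-yl)-3-methyl-4-(triethylsilyloxy)butyl 3-methylbut-2-enoate
Conditions: 3-methylbut-2-enoyl chloride, pyridine, DMAP (cat.), CH2Cl2, 0 °C
Reagents that add atoms: 3-methylbut-2-enoyl chloride CC(C)=CC(Cl)=O
Why: Acylation of the secondary alcohol under pyridine/DMAP installs the final C8 ester early; the weak base limits deconjugation of the acyl donor.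

Step 9
Reactants: 16 (1S,3S)-1-(4-{[(tert-butyldimethylsilyl)oxy]methyl}-5-oxo-2,5-dihydrofuran-3-yl)-3-methyl-4-(triethylsilyloxy)butyl 3-methylbut-2-enoate
Product: 17 (1S,3S)-1-(4-{[(tert-butyldimethylsilyl)oxy]methyl}-5-oxo-2,5-dihydrofuran-3-yl)-3-methyl-4-oxobutyl 3-methylbut-2-enoate
Conditions: (COCl)2, DMSO, CH2Cl2, −78 to −40 °C; Et3N, −78 °C
Reagents that add atoms: none
Why: Swern conditions should cleave the primary triethylsilyl ether through the chlorosulfonium salt and oxidise it in situ to the aldehyde, while the tert-butyldimethylsilyl ether and the α-stereocentre survive at low temperature.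

Step 10
Reactants: 17 (1S,3S)-1-(4-{[(tert-butyldimethylsilyl)oxy]methyl}-5-oxo-2,5-dihydrofuran-3-yl)-3-methyl-4-oxobutyl 3-methylbut-2-enoate
Product: 18 (1S,3S,4R)-1-(4-{[(tert-butyldimethylsilyl)oxy]methyl}-5-oxo-2,5-dihydrofuran-3-yl)-4-hydroxy-3-methylhept-6-en-1-yl 3-methylbut-2-enoate
Conditions: allylboronic acid pinacol ester, (R)-3,3'-bis(2,4,6-triisopropylphenyl)-1,1'-binaphthyl-2,2'-diyl hydrogen phosphate (5 mol%), toluene, −30 °C
Reagents that add atoms: 2-allyl-4,4,5,5-tetramethyl-1,3,2-dioxaborolane C=CCB1OC(C)(C)C(C)(C)O1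
Why: Brønsted-acid-catalysed allylboration through a closed six-membered transition state, in which the chiral phosphate selects the aldehyde face, should give the (R)-carbinol at C1; this centre only serves as a tether and is erased in step 14.

Step 11
Reactants: 18 (1S,3S,4R)-1-(4-{[(tert-butyldimethylsilyl)oxy]methyl}-5-oxo-2,5-dihydrofuran-3-yl)-4-hydroxy-3-methylhept-6-en-1-yl 3-methylbut-2-enoate; 19 (E)-4-methoxypent-3-en-2-one
Product: 20 (1S,3S,4R)-1-(4-{[(tert-butyldimethylsilyl)oxy]methyl}-5-oxo-2,5-dihydrofuran-3-yl)-3-methyl-4-{[(2E)-4-oxopent-2-en-2-yl]oxy}hept-6-en-1-yl 3-methylbut-2-enoate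
Conditions: pyridinium p-toluenesulfonate (10 mol%), toluene, 5 Å molecular sieves, 80 °C
Reagents that add atoms: none
Why: Acid-catalysed vinylogous transesterification (addition–elimination at the β-carbon of the β-methoxy enone), driven by removal of methanol, should give the thermodynamically preferred (E)-β-alkoxy enone.

Step 12
Reactants: 20 (1S,3S,4R)-1-(4-{[(tert-butyldimethylsilyl)oxy]methyl}-5-oxo-2,5-dihydrofuran-3-yl)-3-methyl-4-{[(2E)-4-oxopent-2-en-2-yl]oxy}hept-6-en-1-yl 3-methylbut-2-enoate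
Product: 21 (1S,3S,4R)-1-(4-{[(tert-butyldimethylsilyl)oxy]methyl}-5-oxo-2,5-dihydrofuran-3-yl)-3-methyl-6-oxo-4-{[(2E)-4-oxopent-2-en-2-yl]oxy}hexyl 3-methylbut-2-enoate
Conditions: OsO4 (2 mol%), NaIO4, 2,6-lutidine, dioxane/H2O, 23 °C
Reagents that add atoms: osmium tetroxide O=[Os](=O)(=O)=O (catalytic oxygen carrier); sodium periodate [Na+].[O-]I(=O)(=O)=O
Why: In the Lemieux–Johnson oxidation the catalytic dihydroxylation should occur at the unhindered monosubstituted alkene rather than at the trisubstituted conjugated alkenes, and periodate cleaves the diol to the C3 aldehyde.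

Step 13
Reactants: 21 (1S,3S,4R)-1-(4-{[(tert-butyldimethylsilyl)oxy]methyl}-5-oxo-2,5-dihydrofuran-3-yl)-3-methyl-6-oxo-4-{[(2E)-4-oxopent-2-en-2-yl]oxy}hexyl 3-methylbut-2-enoate
Product: 22 (1S,3S)-1-(4-{[(tert-butyldimethylsilyl)oxy]methyl}-5-oxo-2,5-dihydrofuran-3-yl)-3-[(2R,5S)-5-methyl-4-oxo-5-(2-oxopropyl)oxolan-2-yl]butyl 3-methylbut-2-enoate
Conditions: 2-(pentafluorophenyl)-5a,10b-dihydro-4H,6H-indeno[2,1-b][1,2,4]triazolo[4,3-d][1,4]oxazin-2-ium tetrafluoroborate (aminoindanol-derived, 20 mol%, enantiomer delivering the 5S centre), KN(SiMe3)2 (20 mol%), toluene, 23 °C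
Reagents that add atoms: none
Why: The carbene formed from the triazolium salt adds to the aldehyde carbon C3 to give a Breslow intermediate whose nucleophilic acyl carbon attacks C4, the β-carbon of the (E)-β-alkoxy enone, and proton transfer with loss of the carbene releases the 1,4-diketone (asymmetric intramolecular Stetter reaction; the closest precedent is aldehydes tethered through oxygen to β,β-disubstituted acceptors, which give 2,2-disubstituted furan-3-ones). The one ring closed, the oxolan-3-one, forms in 5-exo-trig mode. The new quaternary stereocentre C4 is controlled by the chiral carbene, which exposes one face of the geometrically pure (E)-acceptor, while the C1 centre only places its side chain trans to the new acetonyl arm and is erased in step 14. The step needs conjugate addition to win over base-induced β-elimination of the vinylogous-ester oxygen from the β-alkoxy aldehyde and over benzoin-type pathways; catalytic base in toluene and the favourable five-membered transition state should secure this. The tetrasubstituted butenolide alkene and the β,β-disubstituted 3-methylbut-2-enoate are too hindered to act as competing acceptors.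

Step 14
Reactants: 22 (1S,3S)-1-(4-{[(tert-butyldimethylsilyl)oxy]methyl}-5-oxo-2,5-dihydrofuran-3-yl)-3-[(2R,5S)-5-methyl-4-oxo-5-(2-oxopropyl)oxolan-2-yl]butyl 3-methylbut-2-enoate
Product: 23 (1S,3S)-1-(4-{[(tert-butyldimethylsilyl)oxy]methyl}-5-oxo-2,5-dihydrofuran-3-yl)-3-[(5S)-5-methyl-4-oxo-5-(2-oxopropyl)-4,5-dihydrofuran-2-yl]butyl 3-methylbut-2-enoate
Conditions: 2-iodoxybenzoic acid (IBX), DMSO/toluene, 70 °C
Reagents that add atoms: none
Why: IBX dehydrogenation of the ring ketone through its only possible enol (towards C2) should introduce the C1=C2 double bond, erase the auxiliary C1 stereocentre and give the 3(2H)-furanone; the methyl ketone has no β-hydrogen and cannot react.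

Step 15
Reactants: 23 (1S,3S)-1-(4-{[(tert-butyldimethylsilyl)oxy]methyl}-5-oxo-2,5-dihydrofuran-3-yl)-3-[(5S)-5-methyl-4-oxo-5-(2-oxopropyl)-4,5-dihydrofuran-2-yl]butyl 3-methylbut-2-enoate
Product: 24 (1S,3S)-3-[(5S)-5-(acetoxymethyl)-5-methyl-4-oxo-4,5-dihydrofuran-2-yl]-1-(4-{[(tert-butyldimethylsilyl)oxy]methyl}-5-oxo-2,5-dihydrofuran-3-yl)butyl 3-methylbut-2-enoate
Conditions: mCPBA, NaHCO3, CH2Cl2, 23 °C
Reagents that add atoms: 3-chloroperbenzoic acid OOC(=O)c1cccc(Cl)c1
Why: In the Baeyer–Villiger oxidation the primary alkyl group migrates in preference to methyl, turning the methyl ketone into the acetate of the C5 alcohol; the vinylogous-ester ketone and the electron-poor alkenes should be inert to the buffered peracid.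

Step 16
Reactants: 24 (1S,3S)-3-[(5S)-5-(acetoxymethyl)-5-methyl-4-oxo-4,5-dihydrofuran-2-yl]-1-(4-{[(tert-butyldimethylsilyl)oxy]methyl}-5-oxo-2,5-dihydrofuran-3-yl)butyl 3-methylbut-2-enoate
Product: 25 (1S,3S)-1-(4-{[(tert-butyldimethylsilyl)oxy]methyl}-5-oxo-2,5-dihydrofuran-3-yl)-3-[(5S)-5-(hydroxymethyl)-5-methyl-4-oxo-4,5-dihydrofuran-2-yl]butyl 3-methylbut-2-enoate
Conditions: immobilised Candida antarctica lipase B, phosphate buffer pH 7/acetone, 30 °C
Reagents that add atoms: none
Why: Lipase-catalysed hydrolysis should remove the unhindered primary acetate at neutral pH, which avoids base-induced retro-aldol loss of formaldehyde and leaves the hindered conjugated ester and the lactone intact.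

Step 17
Reactants: 25 (1S,3S)-1-(4-{[(tert-butyldimethylsilyl)oxy]methyl}-5-oxo-2,5-dihydrofuran-3-yl)-3-[(5S)-5-(hydroxymethyl)-5-methyl-4-oxo-4,5-dihydrofuran-2-yl]butyl 3-methylbut-2-enoate
Product: 26 (1S,3S)-1-(4-{[(tert-butyldimethylsilyl)oxy]methyl}-5-oxo-2,5-dihydrofuran-3-yl)-3-[(5S)-5-formyl-5-methyl-4-oxo-4,5-dihydrofuran-2-yl]butyl 3-methylbut-2-enoate
Conditions: Dess–Martin periodinane, NaHCO3, CH2Cl2, 0 °C
Reagents that add atoms: none
Why: Dess–Martin oxidation under buffered, non-nucleophilic conditions should give the non-enolisable C5 aldehyde, which is used at once because nucleophiles can deformylate it.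

Step 18
Reactants: 26 (1S,3S)-1-(4-{[(tert-butyldimethylsilyl)oxy]methyl}-5-oxo-2,5-dihydrofuran-3-yl)-3-[(5S)-5-formyl-5-methyl-4-oxo-4,5-dihydrofuran-2-yl]butyl 3-methylbut-2-enoate
Product: 29 macrocyclic (E)-enol lactone bearing the C13 tert-butyldimethylsilyl ether (13-O-silyl-13-deacetyl target), via 2-silyloxyfuran 27 (not isolated), via macrocyclic aldol silyl ether 28 (not isolated)
Conditions: t-BuMe2SiOTf, i-Pr2NEt, CH2Cl2 (0.001 mol per litre), −78 to 23 °C; then DBU, 23 °C
Reagents that add atoms: none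
Why: Soft enolisation turns the butenolide into a 2-silyloxyfuran that adds through its γ-carbon C6 to the silyl-activated aldehyde (intramolecular vinylogous Mukaiyama aldol), and the amidine base then effects E1cB loss of silanolate; the ten-membered ring allows only the alkene in which C4 and C7 are cis, which is the (E)-enol lactone of the target.

Step 19
Reactants: 29 macrocyclic (E)-enol lactone bearing the C13 tert-butyldimethylsilyl ether
Product: 30 13-deacetyl target (primary allylic alcohol at C13)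
Conditions: HF·pyridine, pyridine, THF, 0 °C
Reagents that add atoms: none
Why: Fluoride-mediated desilylation of the primary silyl ether under mildly acidic conditions should be tolerated by the enol lactone and the furanone; the C8 hydroxyl is already esterified and lies trans to the lactone carbonyl, so no translactonisation is possible.

Step 20
Reactants: 30 13-deacetyl target
Product: 31 target CNP0102620.1
Conditions: Ac2O, pyridine, DMAP (cat.), CH2Cl2, 0 °C
Reagents that add atoms: acetic anhydride CC(=O)OC(C)=O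
Why: Acetylation of the primary allylic alcohol completes the target without touching any stereocentre.

Compound list

1 | (R)-4-benzyl-3-propanoyl-1,3-oxazolidin-2-one | CCC(=O)N1[C@H](Cc2ccccc2)COC1=O | starting material
2 | 2,3-dibromoprop-1-ene | BrCC(Br)=C | starting material
3 | sodium (Z)-enolate of 1 | C/C=C(\[O-])N1[C@H](Cc2ccccc2)COC1=O.[Na+] | intermediate
4 | (R)-4-benzyl-3-[(2S)-4-bromo-2-methylpent-4-enoyl]-1,3-oxazolidin-2-one | C=C(Br)C[C@H](C)C(=O)N1[C@H](Cc2ccccc2)COC1=O | intermediate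
5 | (2S)-4-bromo-2-methylpent-4-en-1-ol | C=C(Br)C[C@H](C)CO | intermediate
6 | {[(2S)-4-bromo-2-methylpent-4-en-1-yl]oxy}triethylsilane | C=C(Br)C[C@H](C)CO[Si](CC)(CC)CC | intermediate
7 | but-2-yne-1,4-diol | OCC#CCO | starting material
8 | bis(chloromagnesium) but-2-yne-1,4-diolate | Cl[Mg]OCC#CCO[Mg]Cl | intermediate
9 | [(4S)-4-methyl-5-(triethylsilyloxy)pent-1-en-2-yl]magnesium bromide | C=C([Mg]Br)C[C@H](C)CO[Si](CC)(CC)CC | intermediate
10 | cyclic alkenylmagnesium chelate (4-alkenyl-3-[(chloromagnesiooxy)methyl]-2,5-dihydro-1,2-oxamagnesole) | C=C(C[C@H](C)CO[Si](CC)(CC)CC)C1=C(CO[Mg]Cl)[Mg]OC1 | intermediate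
11 | 3-(hydroxymethyl)-4-[(4S)-4-methyl-5-(triethylsilyloxy)pent-1-en-2-yl]furan-2(5H)-one | O=C1OCC(C(=C)C[C@H](C)CO[Si](CC)(CC)CC)=C1CO | intermediate
12 | 3-{[(tert-butyldimethylsilyl)oxy]methyl}-4-[(4S)-4-methyl-5-(triethylsilyloxy)pent-1-en-2-yl]furan-2(5H)-one | O=C1OCC(C(=C)C[C@H](C)CO[Si](CC)(CC)CC)=C1CO[Si](C)(C)C(C)(C)C | intermediate
13 | secondary ozonide (1,2,4-trioxolane) of 12 | O=C1OCC(C2(OCOO2)C[C@H](C)CO[Si](CC)(CC)CC)=C1CO[Si](C)(C)C(C)(C)C | intermediate
14 | 3-{[(tert-butyldimethylsilyl)oxy]methyl}-4-[(3S)-3-methyl-4-(triethylsilyloxy)butanoyl]furan-2(5H)-one | O=C1OCC(C(=O)C[C@H](C)CO[Si](CC)(CC)CC)=C1CO[Si](C)(C)C(C)(C)C | intermediate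
15 | 3-{[(tert-butyldimethylsilyl)oxy]methyl}-4-[(1S,3S)-1-hydroxy-3-methyl-4-(triethylsilyloxy)butyl]furan-2(5H)-one | O=C1OCC([C@@H](O)C[C@H](C)CO[Si](CC)(CC)CC)=C1CO[Si](C)(C)C(C)(C)C | intermediate
16 | (1S,3S)-1-(4-{[(tert-butyldimethylsilyl)oxy]methyl}-5-oxo-2,5-dihydrofuran-3-yl)-3-methyl-4-(triethylsilyloxy)butyl 3-methylbut-2-enoate | O=C1OCC([C@@H](OC(=O)C=C(C)C)C[C@H](C)CO[Si](CC)(CC)CC)=C1CO[Si](C)(C)C(C)(C)C | intermediate
17 | (1S,3S)-1-(4-{[(tert-butyldimethylsilyl)oxy]methyl}-5-oxo-2,5-dihydrofuran-3-yl)-3-methyl-4-oxobutyl 3-methylbut-2-enoate | O=C1OCC([C@@H](OC(=O)C=C(C)C)C[C@H](C)C=O)=C1CO[Si](C)(C)C(C)(C)C | intermediate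
18 | (1S,3S,4R)-1-(4-{[(tert-butyldimethylsilyl)oxy]methyl}-5-oxo-2,5-dihydrofuran-3-yl)-4-hydroxy-3-methylhept-6-en-1-yl 3-methylbut-2-enoate | O=C1OCC([C@@H](OC(=O)C=C(C)C)C[C@H](C)[C@H](O)CC=C)=C1CO[Si](C)(C)C(C)(C)C | intermediate
19 | (E)-4-methoxypent-3-en-2-one | CO/C(C)=C/C(C)=O | starting material
20 | (1S,3S,4R)-1-(4-{[(tert-butyldimethylsilyl)oxy]methyl}-5-oxo-2,5-dihydrofuran-3-yl)-3-methyl-4-{[(2E)-4-oxopent-2-en-2-yl]oxy}hept-6-en-1-yl 3-methylbut-2-enoate | CC(=O)/C=C(\C)O[C@H](CC=C)[C@@H](C)C[C@H](OC(=O)C=C(C)C)C1=C(CO[Si](C)(C)C(C)(C)C)C(=O)OC1 | intermediate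
21 | (1S,3S,4R)-1-(4-{[(tert-butyldimethylsilyl)oxy]methyl}-5-oxo-2,5-dihydrofuran-3-yl)-3-methyl-6-oxo-4-{[(2E)-4-oxopent-2-en-2-yl]oxy}hexyl 3-methylbut-2-enoate | CC(=O)/C=C(\C)O[C@H](CC=O)[C@@H](C)C[C@H](OC(=O)C=C(C)C)C1=C(CO[Si](C)(C)C(C)(C)C)C(=O)OC1 | intermediate
22 | (1S,3S)-1-(4-{[(tert-butyldimethylsilyl)oxy]methyl}-5-oxo-2,5-dihydrofuran-3-yl)-3-[(2R,5S)-5-methyl-4-oxo-5-(2-oxopropyl)oxolan-2-yl]butyl 3-methylbut-2-enoate | CC(=O)C[C@]1(C)O[C@H](CC1=O)[C@@H](C)C[C@H](OC(=O)C=C(C)C)C2=C(CO[Si](C)(C)C(C)(C)C)C(=O)OC2 | intermediate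
23 | (1S,3S)-1-(4-{[(tert-butyldimethylsilyl)oxy]methyl}-5-oxo-2,5-dihydrofuran-3-yl)-3-[(5S)-5-methyl-4-oxo-5-(2-oxopropyl)-4,5-dihydrofuran-2-yl]butyl 3-methylbut-2-enoate | CC(=O)C[C@]1(C)OC(=CC1=O)[C@@H](C)C[C@H](OC(=O)C=C(C)C)C2=C(CO[Si](C)(C)C(C)(C)C)C(=O)OC2 | intermediate
24 | (1S,3S)-3-[(5S)-5-(acetoxymethyl)-5-methyl-4-oxo-4,5-dihydrofuran-2-yl]-1-(4-{[(tert-butyldimethylsilyl)oxy]methyl}-5-oxo-2,5-dihydrofuran-3-yl)butyl 3-methylbut-2-enoate | CC(=O)OC[C@]1(C)OC(=CC1=O)[C@@H](C)C[C@H](OC(=O)C=C(C)C)C2=C(CO[Si](C)(C)C(C)(C)C)C(=O)OC2 | intermediate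
25 | (1S,3S)-1-(4-{[(tert-butyldimethylsilyl)oxy]methyl}-5-oxo-2,5-dihydrofuran-3-yl)-3-[(5S)-5-(hydroxymethyl)-5-methyl-4-oxo-4,5-dihydrofuran-2-yl]butyl 3-methylbut-2-enoate | OC[C@]1(C)OC(=CC1=O)[C@@H](C)C[C@H](OC(=O)C=C(C)C)C2=C(CO[Si](C)(C)C(C)(C)C)C(=O)OC2 | intermediate
26 | (1S,3S)-1-(4-{[(tert-butyldimethylsilyl)oxy]methyl}-5-oxo-2,5-dihydrofuran-3-yl)-3-[(5S)-5-formyl-5-methyl-4-oxo-4,5-dihydrofuran-2-yl]butyl 3-methylbut-2-enoate | O=C[C@]1(C)OC(=CC1=O)[C@@H](C)C[C@H](OC(=O)C=C(C)C)C2=C(CO[Si](C)(C)C(C)(C)C)C(=O)OC2 | intermediate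
27 | 2-(tert-butyldimethylsilyloxy)furan formed from the butenolide of 26 | O=C[C@]1(C)OC(=CC1=O)[C@@H](C)C[C@H](OC(=O)C=C(C)C)c2coc(O[Si](C)(C)C(C)(C)C)c2CO[Si](C)(C)C(C)(C)C | intermediate
28 | macrocyclic vinylogous aldol adduct as its C5 silyl ether (mixture at C5 and C6) | CC(C)(C)[Si](C)(C)OCC1=C2C(OC1=O)C(O[Si](C)(C)C(C)(C)C)[C@]3(C)OC(=CC3=O)[C@@H](C)C[C@@H]2OC(=O)C=C(C)C | intermediate
29 | macrocyclic (E)-enol lactone bearing the C13 tert-butyldimethylsilyl ether | CC(C)(C)[Si](C)(C)OCC1=C2/C(=C\[C@]3(C)OC(=CC3=O)[C@@H](C)C[C@@H]2OC(=O)C=C(C)C)OC1=O | intermediate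
30 | 13-deacetyl target (C13 primary alcohol) | OCC1=C2/C(=C\[C@]3(C)OC(=CC3=O)[C@@H](C)C[C@@H]2OC(=O)C=C(C)C)OC1=O | intermediate
31 | CNP0102620.1 | CC(=O)OCC1=C2/C(=C\[C@]3(C)OC(=CC3=O)[C@@H](C)C[C@@H]2OC(=O)C=C(C)C)OC1=O | target

Total step count: 20. Longest linear sequence: 20 steps, from 1 to 31.

Steps most likely to fail

Step 18. Closure of the ten-membered ring may be outrun by intermolecular aldol oligomerisation, the hindered aldehyde may be lost by deformylation, and C10 may epimerise under the amine base. The fallback closes the same ring by an intramolecular Wittig olefination. It sets out from alcohol 25. Double silylation with Me3SiOTf/Et3N should give the bis-silylated 2-(trimethylsilyloxy)furan F1, which N-bromosuccinimide brominates at the free furan α-carbon (C6). Mild acidic work-up frees the primary alcohol and gives the γ-bromobutenolide F2. Triphenylphosphine in MeCN should convert it into the phosphonium bromide F3, and Dess–Martin oxidation gives the aldehyde phosphonium salt F4. Triethylamine at high dilution then generates the stabilised phosphorane F5, whose intramolecular Wittig reaction forms the C5=C6 double bond in the only ring-compatible geometry and comes back to the route at 29.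

Step 13. The β-alkoxy aldehyde may undergo β-elimination before the carbene engages it, or catalyst and substrate may be mismatched so that the two faces of the acceptor are poorly differentiated. The fallback sets the quaternary centre by substrate control in a radical cyclisation and sets out from aldehyde 17. Allylboration with the (S)-configured phosphoric acid should give the epimeric (4S)-homoallylic alcohol F6. Transetherification with 19 gives the (E)-enol ether F7, and Lemieux–Johnson cleavage gives the aldehyde F8. Thiol-catalysed generation of the acyl radical (tert-dodecanethiol, azobisisobutyronitrile, benzene, 80 °C) and its 5-exo cyclisation through a chair-like transition state, with the C1 substituent pseudo-equatorial, should place that substituent cis to the acetonyl arm and give the (2S,5S)-oxolanone F9, which differs from 22 only at C1. IBX dehydrogenation of it comes back to the route at 23.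

Step 4. Addition of the hindered alkenyl Grignard reagent to the alkynediolate may be sluggish, and the reagent may be consumed by proton transfer or homocoupling. The fallback assembles the butenolide by cross-coupling and sets out from vinyl bromide 6. Miyaura borylation (bis(pinacolato)diboron, PdCl2(PPh3)2, PPh3, KOPh, toluene, 50 °C) should give the alkenyl pinacol boronate F10. Suzuki–Miyaura coupling with commercial 3,4-dibromofuran-2(5H)-one, which reacts first at its β-bromide (PdCl2(MeCN)2, AsPh3, Ag2O, THF, 65 °C), gives the 3-bromo-4-alkenylbutenolide F11. Stille coupling of it with (tributylstannyl)methanol (Pd(PPh3)4, dioxane, 80 °C) installs the hydroxymethyl group and comes back to the route at 11.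

Further compounds

F1 | step 18 | bis-silylated 2-(trimethylsilyloxy)furan from 25 | C[Si](C)(C)OC[C@]1(C)OC(=CC1=O)[C@@H](C)C[C@H](OC(=O)C=C(C)C)c2coc(O[Si](C)(C)C)c2CO[Si](C)(C)C(C)(C)C
F2 | step 18 | γ-bromobutenolide alcohol (C6 bromide of 25, both C6 epimers) | OC[C@]1(C)OC(=CC1=O)[C@@H](C)C[C@H](OC(=O)C=C(C)C)C2=C(CO[Si](C)(C)C(C)(C)C)C(=O)OC2Br
F3 | step 18 | triphenylphosphonium bromide of the butenolide γ-carbon (alcohol) | OC[C@]1(C)OC(=CC1=O)[C@@H](C)C[C@H](OC(=O)C=C(C)C)C2=C(CO[Si](C)(C)C(C)(C)C)C(=O)OC2[P+](c3ccccc3)(c3ccccc3)c3ccccc3.[Br-]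
F4 | step 18 | aldehyde phosphonium bromide | O=C[C@]1(C)OC(=CC1=O)[C@@H](C)C[C@H](OC(=O)C=C(C)C)C2=C(CO[Si](C)(C)C(C)(C)C)C(=O)OC2[P+](c3ccccc3)(c3ccccc3)c3ccccc3.[Br-]
F5 | step 18 | stabilised phosphorane of the aldehyde | O=C[C@]1(C)OC(=CC1=O)[C@@H](C)C[C@H](OC(=O)C=C(C)C)C2=C(CO[Si](C)(C)C(C)(C)C)C(=O)OC2=P(c3ccccc3)(c3ccccc3)c3ccccc3
F6 | step 13 | (1S,3S,4S)-1-(4-{[(tert-butyldimethylsilyl)oxy]methyl}-5-oxo-2,5-dihydrofuran-3-yl)-4-hydroxy-3-methylhept-6-en-1-yl 3-methylbut-2-enoate | O=C1OCC([C@@H](OC(=O)C=C(C)C)C[C@H](C)[C@@H](O)CC=C)=C1CO[Si](C)(C)C(C)(C)C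
F7 | step 13 | (4S)-epimer of enol ether 20 | CC(=O)/C=C(\C)O[C@@H](CC=C)[C@@H](C)C[C@H](OC(=O)C=C(C)C)C1=C(CO[Si](C)(C)C(C)(C)C)C(=O)OC1
F8 | step 13 | (4S)-epimer of aldehyde 21 | CC(=O)/C=C(\C)O[C@@H](CC=O)[C@@H](C)C[C@H](OC(=O)C=C(C)C)C1=C(CO[Si](C)(C)C(C)(C)C)C(=O)OC1
F9 | step 13 | (2S,5S)-oxolan-3-one, C1 epimer of 22 | CC(=O)C[C@]1(C)O[C@@H](CC1=O)[C@@H](C)C[C@H](OC(=O)C=C(C)C)C2=C(CO[Si](C)(C)C(C)(C)C)C(=O)OC2
F10 | step 4 | triethyl{[(2S)-2-methyl-4-(4,4,5,5-tetramethyl-1,3,2-dioxaborolan-2-yl)pent-4-en-1-yl]oxy}silane | C=C(C[C@H](C)CO[Si](CC)(CC)CC)B1OC(C)(C)C(C)(C)O1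
F11 | step 4 | 3-bromo-4-[(4S)-4-methyl-5-(triethylsilyloxy)pent-1-en-2-yl]furan-2(5H)-one | O=C1OCC(C(=C)C[C@H](C)CO[Si](CC)(CC)CC)=C1Br
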